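**Plan**

1. Cuts: the C(sp3)–C(sp2) bond between the CH2CH2 linker and C5′ of the hydroazulene (B-alkyl Suzuki), then O1–C2 and C5a–C6 of the bicyclic ether in one operation, then in the hydroazulene the two bonds of a two-carbon ring enlargement and C1′–C8a′ (ketyl–enone cyclisation).
2. Enabling feature: in ring A (oxepane) the ether oxygen joins the CMe2 carbon C2 to the ring-fusion CH C9a of ring B (cyclohexane); C9a lies next to the quaternary C5a–CH3 and the acetoxy carbon C3 next to C2. This is the imprint of a 6,7:10,11-diepoxy farnesyl-type chain whose inner epoxide oxygen opens the outer epoxide and whose C2=C3 unit closes ring B.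
3. Left half: geranyl bromide and methyl acetoacetate give a Z-allylsilane bis-epoxide; rings A and B form together in step 7; ozonolysis, methyl addition, acetylation and a vinyl group follow.
4. Right half: (S)-4-silyloxycyclopentenone gives a cyclopentenone that closes five-membered ring D with SmI2; the resulting cyclopentanone is enlarged to seven-membered ring C and converted into a dienyl triflate.
5. Union by hydroboration/Suzuki coupling, then enone reduction and desilylation.
6. Stereochemistry: C3, C5a, C9a from the Shi epoxides; C6 from the chair transition state and the Z-allylsilane; C7 from equatorial methyl attack; C3a′ from the silyloxy enone; C8a′ and C1′ from the forced cis fusion and the ketyl geometry; C7′ from the CBS catalyst.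

Key step: step 7

Remark: locants follow 1-benzoxepine numbering for the bicyclic ether and azulene numbering (primed) for the hydroazulene; the D-fructose-derived Shi ketone is taken to give (R,R)-epoxides from E-trisubstituted alkenes; the two cyclobutane centres of 27 and 28 are written for convex-face addition and vanish in step 20; 30 is a keto–enol mixture at C6′.

**Route**

Step 1
Reactants: 1 methyl acetoacetate; 2 geranyl bromide
Product: 3 methyl (6E)-7,11-dimethyl-3-oxododeca-6,10-dienoate
Conditions: NaH, THF, 0 °C; n-BuLi, 0 °C; then 2, 0 °C → rt; 1 M HCl quench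
Reagents that add atoms: none
Why: The acetoacetate dianion is alkylated at its terminal carbon by the allylic bromide in a direct SN2 displacement (β-keto ester dianion alkylation), which keeps the E-alkene.

Step 2
Reactants: 3 β-keto ester
Product: 4 methyl (2Z,6E)-7,11-dimethyl-3-(trifluoromethanesulfonyloxy)dodeca-2,6,10-trienoate
Conditions: Tf2O, aq. LiOH, toluene, 5 °C
Reagents that add atoms: trifluoromethanesulfonic anhydride, O=S(=O)(OS(=O)(=O)C(F)(F)F)C(F)(F)F
Why: O-Sulfonylation of the lithium-chelated enolate (enol triflate formation) should place OTf cis to the ester, giving the Z-isomer that later fixes the allylsilane geometry.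

Step 3
Reactants: 4 Z-enol triflate; 5 (trimethylsilyl)methylmagnesium chloride
Product: 6 methyl (2Z,6E)-7,11-dimethyl-3-[(trimethylsilyl)methyl]dodeca-2,6,10-trienoate
Conditions: Ni(acac)2 (5 mol %), THF, 0 °C → rt
Reagents that add atoms: none
Why: Nickel-catalysed Kumada–Corriu coupling replaces OTf with retention of alkene geometry, giving the Z-allylsilane in deactivated enoate form.

Step 4
Reactants: 6 triene ester
Product: 7 methyl (2Z,6R,7R,10R)-6,7:10,11-diepoxy-7,11-dimethyl-3-[(trimethylsilyl)methyl]dodec-2-enoate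
Conditions: D-fructose-derived Shi ketone (0.6 equiv), KHSO5 (Oxone), K2CO3, Bu4NHSO4, borate buffer, MeCN–CH2(OMe)2–H2O, 0 °C
Reagents that add atoms: potassium peroxymonosulfate, [K+].[O-]S(=O)(=O)OO
Why: Shi epoxidation should oxidise both electron-rich trisubstituted alkenes from the face set by the chiral dioxirane, giving the (6R,7R) and (10R) epoxides, while the electron-poor silylmethyl enoate is left alone.

Step 5
Reactants: 7 bis-epoxy ester
Product: 8 (2Z,6R,7R,10R)-6,7:10,11-diepoxy-7,11-dimethyl-3-[(trimethylsilyl)methyl]dodec-2-en-1-ol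
Conditions: i-Bu2AlH (2.3 equiv), CH2Cl2, −78 °C; aq. KNaC4H4O6
Reagents that add atoms: none
Why: 1,2-Reduction of the conjugated ester by the aluminium hydride at −78 °C should spare the trisubstituted epoxides and the allylsilane.

Step 6
Reactants: 8 allylic alcohol
Product: 9 (2Z,6R,7R,10R)-6,7:10,11-diepoxy-7,11-dimethyl-1-(triethylsilyloxy)-3-[(trimethylsilyl)methyl]dodec-2-ene
Conditions: Et3SiCl, imidazole, CH2Cl2, 0 °C
Reagents that add atoms: chlorotriethylsilane, CC[Si](Cl)(CC)CC
Why: Silyl ether formation gives a spectator group that tolerates Me3SiOTf and Grignard reagents, is orthogonal to the later acetate and can be oxidised directly to the aldehyde.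

Step 7
Reactants: 9 Z-allylsilane bis-epoxide
Product: 11 (3R,5aR,6S,9aR)-2,2,5a-trimethyl-7-methylidene-6-[(triethylsilyloxy)methyl]decahydro-1-benzoxepin-3-ol, via trimethylsilyl ether 10 (not isolated)
Conditions: Me3SiOTf (1.1 equiv), 2,6-di-tert-butyl-4-methylpyridine, CH2Cl2, −78 °C; then K2CO3, MeOH, 0 °C
Reagents that add atoms: none
Why: Me3SiOTf silylates the terminal epoxide, the oxygen of the neighbouring epoxide opens it at the CMe2 carbon, and the bicyclic epoxonium ion is opened at its methyl-bearing carbon by the γ-carbon of the allylsilane, loss of Me3Si+ leaving the exocyclic methylene; this is the known Lewis-acid tandem oxa-/carbacyclisation of 1,5-diepoxides with an allylsilane terminator. Ring A arises by endo attack of oxygen on the terminal epoxide (a six-membered oxonium ring first, the oxepane once the O–C5a bond of the epoxonium breaks), and ring B by 6-endo attack of carbon with both inner epoxide carbons inside the ring. C3 and C9a keep the configurations of the epoxide CH carbons because their C–O bonds are not broken, and C5a is set by inversion, which with the trans-epoxide gives the trans ring fusion. C6 is set by the chair transition state, in which the CH2OSiEt3 group, trans to the chain on the Z-allylsilane, lies equatorial and so cis to the angular methyl. The step needs endo opening of both epoxides and a termination faster than hydride shift or elimination: the first is secured because each opening occurs at a tertiary carbon, the second by the nucleophilic allylsilane and the hindered pyridine base at −78 °C.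

Step 8
Reactants: 11 methylidene alcohol
Product: 12 (3R,5aR,6S,9aR)-3-hydroxy-2,2,5a-trimethyl-6-[(triethylsilyloxy)methyl]octahydro-1-benzoxepin-7(2H)-one
Conditions: O3, NaHCO3, CH2Cl2–MeOH, −78 °C; Me2S
Reagents that add atoms: ozone, [O-][O+]=O
Why: Ozonolysis with reductive work-up cleaves the only alkene to the ring B ketone and leaves the silyl ether and the free alcohol untouched.

Step 9
Reactants: 12 ketone
Product: 13 (3R,5aR,6S,7S,9aR)-2,2,5a,7-tetramethyl-6-[(triethylsilyloxy)methyl]decahydro-1-benzoxepine-3,7-diol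
Conditions: MeMgBr (4 equiv), CeCl3 (anhydrous), THF, −78 °C
Reagents that add atoms: methylmagnesium bromide, C[Mg]Br
Why: The organocerium reagent adds to the enolisable β-silyloxy ketone without elimination and should attack equatorially because the axial path is blocked by the 1,3-diaxial angular methyl, giving the axial (7S) tertiary alcohol.

Step 10
Reactants: 13 diol
Product: 14 (3R,5aR,6S,7S,9aR)-7-hydroxy-2,2,5a,7-tetramethyl-6-[(triethylsilyloxy)methyl]decahydro-1-benzoxepin-3-yl acetate
Conditions: Ac2O, pyridine, DMAP, CH2Cl2, rt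
Reagents that add atoms: acetic anhydride, CC(=O)OC(C)=O
Why: DMAP-catalysed acylation esterifies only the secondary alcohol, because the hindered tertiary alcohol does not react under these conditions.

Step 11
Reactants: 14 hydroxy acetate
Product: 15 (3R,5aR,6S,7S,9aR)-2,2,5a,7-tetramethyl-7-(triethylsilyloxy)-6-[(triethylsilyloxy)methyl]decahydro-1-benzoxepin-3-yl acetate
Conditions: Et3SiOTf, 2,6-lutidine, CH2Cl2, 0 °C → rt
Reagents that add atoms: triethylsilyl trifluoromethanesulfonate, CC[Si](CC)(CC)OS(=O)(=O)C(F)(F)F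
Why: The silyl triflate silylates the hindered tertiary alcohol, so that no β-hydroxy aldehyde prone to retro-aldol cleavage arises in the next two steps.

Step 12
Reactants: 15 bis-silyl ether
Product: 16 (3R,5aR,6R,7S,9aR)-6-formyl-2,2,5a,7-tetramethyl-7-(triethylsilyloxy)decahydro-1-benzoxepin-3-yl acetate
Conditions: (COCl)2, DMSO, CH2Cl2, −78 → −30 °C; Et3N
Reagents that add atoms: none
Why: Under Swern conditions a primary triethylsilyl ether is cleaved and oxidised directly to the aldehyde while the tertiary silyl ether and the acetate stay; the equatorial aldehyde is the stable epimer.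

Step 13
Reactants: 16 aldehyde
Product: 17 (3R,5aR,6R,7S,9aR)-6-ethenyl-2,2,5a,7-tetramethyl-7-(triethylsilyloxy)decahydro-1-benzoxepin-3-yl acetate
Conditions: Ph3PCH3Br, KN(SiMe3)2, THF, −78 → 0 °C
Reagents that add atoms: methyltriphenylphosphonium bromide, C[P+](c1ccccc1)(c1ccccc1)c1ccccc1.[Br-]
Why: Wittig methylenation of the aldehyde at low temperature gives the terminal alkene for hydroboration, the acetate reacting far more slowly than the aldehyde.

Step 14
Reactants: 18 (S)-4-(tert-butyldimethylsilyloxy)cyclopent-2-en-1-one; 19 but-3-en-1-ylmagnesium bromide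
Product: 21 (S)-4-(but-3-en-1-yl)cyclopent-2-en-1-one, via trans-silyloxy ketone 20 (not isolated)
Conditions: CuBr·SMe2 (15 mol %), Me3SiCl, THF, −78 °C; 1 M HCl; then DBU, CH2Cl2, 0 °C
Reagents that add atoms: none
Why: Copper-catalysed conjugate addition occurs anti to the silyloxy group and E1cB loss of silanolate gives the 4-substituted enone (conjugate addition–elimination), so the silyloxy stereocentre is traded for the future C3a′.

Step 15
Reactants: 21 4-butenyl enone
Product: 23 (R)-4-(but-3-en-1-yl)-5,5-dimethylcyclopent-2-en-1-one, via trans-5-methyl enone 22 (not isolated)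
Conditions: LiN(i-Pr)2 (1.1 equiv), THF, −78 °C, MeI; then LiN(i-Pr)2 (1.2 equiv), −78 °C, MeI, DMPU, → 0 °C
Reagents that add atoms: iodomethane, CI
Why: Kinetic deprotonation at C5 and methylation, carried out twice (enolate alkylation), installs the gem-dimethyl group without touching the C4 stereocentre.

Step 16
Reactants: 23 dimethyl enone
Product: 24 (R)-5,5-dimethyl-4-(3-oxobutyl)cyclopent-2-en-1-one
Conditions: PdCl2 (10 mol %), CuCl, O2 (1 atm), DMF–H2O, rt
Reagents that add atoms: water, O
Why: Tsuji–Wacker oxidation converts the terminal alkene into the methyl ketone with Markovnikov selectivity, the electron-poor enone alkene being inert.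

Step 17
Reactants: 24 keto enone
Product: 25 (3aR,4R,6aR)-4-hydroxy-1,1,4-trimethylhexahydropentalen-2(1H)-one
Conditions: SmI2 (2.5 equiv), HMPA, t-BuOH (2 equiv), THF, −78 °C
Reagents that add atoms: none
Why: Reductive ketyl–olefin cyclisation (5-exo onto the enone β-carbon) must give the cis-fused diquinane because the three-atom tether sits on the adjacent ring carbon, and the samarium-bound ketyl oxygen should turn away from the ring to the convex face, placing the hydroxyl cis to both ring-fusion hydrogens.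

Step 18
Reactants: 25 diquinane ketol
Product: 26 1,1,4-trimethyl-2,4-bis(trimethylsilyloxy)-1,3a,4,5,6,6a-hexahydropentalene (stereocentres as in 25)
Conditions: Me3SiOTf (2.5 equiv), Et3N, CH2Cl2, 0 °C
Reagents that add atoms: trimethylsilyl trifluoromethanesulfonate, C[Si](C)(C)OS(=O)(=O)C(F)(F)F
Why: The ketone can enolise on one side only, so silyl triflate and amine give a single silyl enol ether and silylate the tertiary alcohol in the same operation.

Step 19
Reactants: 26 silyl enol ether
Product: 27 dichlorocyclobutanone adduct (CCl2 on the silyloxy carbon and C=O on the former enol CH)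
Conditions: Cl2CHCOCl, Et3N (slow addition), hexane, rt
Reagents that add atoms: dichloroacetyl chloride, O=C(Cl)C(Cl)Cl
Why: Dichloroketene made in the flask undergoes [2+2] cycloaddition with the silyl enol ether, its carbonyl carbon bonding to the unsubstituted enol carbon, as in the known two-carbon enlargement of cyclic ketones; the ketene is reactive enough to add to fully substituted alkenes.

Step 20
Reactants: 27 dichlorocyclobutanone
Product: 29 (1R,3aR,8aR)-1-hydroxy-1,4,4-trimethyloctahydroazulene-5,7-dione, via dechlorinated cyclobutanone 28 (not isolated)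
Conditions: Zn dust, AcOH, i-PrOH–H2O, 0 °C → rt; then 65 °C
Reagents that add atoms: none
Why: Zinc removes both chlorines (reductive dechlorination), and hydrolysis of the silyloxycyclobutanone triggers retro-aldol cleavage of the bond shared by the two rings, enlarging the cyclopentanone to the seven-membered 1,3-dione.

Step 21
Reactants: 29 1,3-dione
Product: 30 (1R,3aR,8aR)-1-hydroxy-1,4,4,6-tetramethyloctahydroazulene-5,7-dione
Conditions: MeI (1.2 equiv), K2CO3, acetone, 50 °C
Reagents that add atoms: iodomethane, CI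
Why: C-Alkylation of the 1,3-dione enolate at the carbon between the carbonyls introduces the future alkene methyl group.

Step 22
Reactants: 30 2-methyl-1,3-dione
Product: 31 (1R,3aR,8aR)-1,4,4,6-tetramethyl-1,7-bis(triethylsilyloxy)-2,3,3a,4,8,8a-hexahydroazulen-5(1H)-one
Conditions: Et3SiOTf (2.5 equiv), Et3N, CH2Cl2, −78 → 0 °C
Reagents that add atoms: triethylsilyl trifluoromethanesulfonate, CC[Si](CC)(CC)OS(=O)(=O)C(F)(F)F
Why: O-Silylation of the enolised dione should occur at the oxygen remote from the gem-dimethyl group, leaving the free ketone next to the quaternary carbon, and the tertiary alcohol is silylated in the same step.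

Step 23
Reactants: 31 vinylogous silyl ester
Product: 32 1,4,4,6-tetramethyl-1,7-bis(triethylsilyloxy)-1,2,3,3a,4,8a-hexahydroazulen-5-yl trifluoromethanesulfonate (stereocentres as in 31)
Conditions: KN(SiMe3)2 (1.2 equiv), THF, −78 °C; PhNTf2, −78 → 0 °C
Reagents that add atoms: N-phenylbis(trifluoromethanesulfonimide), O=S(=O)(N(c1ccccc1)S(=O)(=O)C(F)(F)F)C(F)(F)F
Why: With the α′ position quaternary the base can only remove a γ-proton at C8′, and O-sulfonylation of the extended enolate (enol triflate formation from a dienolate) puts the triflate on the carbon next to the gem-dimethyl group.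

Step 24
Reactants: 17 vinyl acetate; 32 dienyl triflate
Product: 35 (3R,5aR,6R,7S,9aR)-2,2,5a,7-tetramethyl-6-{2-[(1R,3aR,8aR)-1,4,4,6-tetramethyl-7-oxo-1-(triethylsilyloxy)-1,2,3,3a,4,7,8,8a-octahydroazulen-5-yl]ethyl}-7-(triethylsilyloxy)decahydro-1-benzoxepin-3-yl acetate, via alkyl-9-BBN 33 (not isolated), via silyl dienol ether 34 (not isolated)
Conditions: 9-BBN-H, THF, rt → 40 °C; then 32, Pd(dppf)Cl2 (10 mol %), AsPh3, aq. K3PO4, DMF, rt; then 0.5 M HCl, THF, 0 °C
Reagents that add atoms: none
Why: Anti-Markovnikov hydroboration of the vinyl group and B-alkyl Suzuki–Miyaura coupling with the triflate form the C(sp3)–C(sp2) bond, and dilute acid hydrolyses the silyl dienol ether to the conjugated enone while the tertiary silyl ethers and the acetate survive.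

Step 25
Reactants: 35 enone
Product: 36 the (7′R)-allylic alcohol of 35 (7′-oxo replaced by 7′-hydroxy; both tertiary triethylsilyl ethers kept)
Conditions: (S)-2-methyl-CBS-oxazaborolidine (1 equiv), catecholborane, toluene, −78 → −40 °C
Reagents that add atoms: none
Why: Corey–Bakshi–Shibata reduction with the (S)-catalyst treats the tetrasubstituted alkenyl side of the enone as the large group and should deliver hydride to give the (7′R)-alcohol under reagent control.

Step 26
Reactants: 36 bis-silyl ether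
Product: 37 (3R,5aR,6R,7S,9aR)-6-{2-[(1R,3aR,7R,8aR)-1,7-dihydroxy-1,4,4,6-tetramethyl-1,2,3,3a,4,7,8,8a-octahydroazulen-5-yl]ethyl}-7-hydroxy-2,2,5a,7-tetramethyldecahydro-1-benzoxepin-3-yl acetate (CNP0157376.1)
Conditions: HF·pyridine, pyridine, THF, 0 °C → rt
Reagents that add atoms: none
Why: Buffered fluoride desilylation cleaves the two tertiary triethylsilyl ethers without touching the acetate or ionising the allylic alcohol.

**Compound list**

1 | methyl acetoacetate | COC(=O)CC(C)=O | starting material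
2 | geranyl bromide | CC(C)=CCC/C(C)=C/CBr | starting material
3 | methyl (6E)-7,11-dimethyl-3-oxododeca-6,10-dienoate | COC(=O)CC(=O)CC/C=C(C)/CCC=C(C)C | intermediate
4 | methyl (2Z,6E)-7,11-dimethyl-3-(trifluoromethanesulfonyloxy)dodeca-2,6,10-trienoate | COC(=O)/C=C(OS(=O)(=O)C(F)(F)F)/CC/C=C(C)/CCC=C(C)C | intermediate
5 | (trimethylsilyl)methylmagnesium chloride | C[Si](C)(C)C[Mg]Cl | starting material
6 | methyl (2Z,6E)-7,11-dimethyl-3-[(trimethylsilyl)methyl]dodeca-2,6,10-trienoate | COC(=O)/C=C(C[Si](C)(C)C)/CC/C=C(C)/CCC=C(C)C | intermediate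
7 | methyl (2Z,6R,7R,10R)-6,7:10,11-diepoxy-7,11-dimethyl-3-[(trimethylsilyl)methyl]dodec-2-enoate | CC1(C)O[C@@H]1CC[C@@]2(C)O[C@@H]2CC/C(C[Si](C)(C)C)=C/C(=O)OC | intermediate
8 | (2Z,6R,7R,10R)-6,7:10,11-diepoxy-7,11-dimethyl-3-[(trimethylsilyl)methyl]dodec-2-en-1-ol | CC1(C)O[C@@H]1CC[C@@]2(C)O[C@@H]2CC/C(C[Si](C)(C)C)=C/CO | intermediate
9 | triethylsilyl ether of 8 (Z-allylsilane bis-epoxide) | CC1(C)O[C@@H]1CC[C@@]2(C)O[C@@H]2CC/C(C[Si](C)(C)C)=C/CO[Si](CC)(CC)CC | intermediate
10 | 3-O-trimethylsilyl ether of 11 | C[Si](C)(C)O[C@@H]1CC[C@]2(C)[C@@H](CO[Si](CC)(CC)CC)C(=C)CC[C@H]2OC1(C)C | intermediate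
11 | (3R,5aR,6S,9aR)-2,2,5a-trimethyl-7-methylidene-6-[(triethylsilyloxy)methyl]decahydro-1-benzoxepin-3-ol (trans-fused; 6-substituent cis to 5a-methyl) | O[C@@H]1CC[C@]2(C)[C@@H](CO[Si](CC)(CC)CC)C(=C)CC[C@H]2OC1(C)C | intermediate
12 | (3R,5aR,6S,9aR)-3-hydroxy-2,2,5a-trimethyl-6-[(triethylsilyloxy)methyl]octahydro-1-benzoxepin-7(2H)-one | O[C@@H]1CC[C@]2(C)[C@@H](CO[Si](CC)(CC)CC)C(=O)CC[C@H]2OC1(C)C | intermediate
13 | (3R,5aR,6S,7S,9aR)-2,2,5a,7-tetramethyl-6-[(triethylsilyloxy)methyl]decahydro-1-benzoxepine-3,7-diol | O[C@@H]1CC[C@]2(C)[C@@H](CO[Si](CC)(CC)CC)[C@@](C)(O)CC[C@H]2OC1(C)C | intermediate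
14 | 3-O-acetate of 13 | CC(=O)O[C@@H]1CC[C@]2(C)[C@@H](CO[Si](CC)(CC)CC)[C@@](C)(O)CC[C@H]2OC1(C)C | intermediate
15 | 7-O-triethylsilyl ether of 14 | CC(=O)O[C@@H]1CC[C@]2(C)[C@@H](CO[Si](CC)(CC)CC)[C@@](C)(O[Si](CC)(CC)CC)CC[C@H]2OC1(C)C | intermediate
16 | (3R,5aR,6R,7S,9aR)-6-formyl-2,2,5a,7-tetramethyl-7-(triethylsilyloxy)decahydro-1-benzoxepin-3-yl acetate | CC(=O)O[C@@H]1CC[C@]2(C)[C@@H](C=O)[C@@](C)(O[Si](CC)(CC)CC)CC[C@H]2OC1(C)C | intermediate
17 | (3R,5aR,6R,7S,9aR)-6-ethenyl-2,2,5a,7-tetramethyl-7-(triethylsilyloxy)decahydro-1-benzoxepin-3-yl acetate | CC(=O)O[C@@H]1CC[C@]2(C)[C@@H](C=C)[C@@](C)(O[Si](CC)(CC)CC)CC[C@H]2OC1(C)C | intermediate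
18 | (S)-4-(tert-butyldimethylsilyloxy)cyclopent-2-en-1-one | O=C1C=C[C@@H](O[Si](C)(C)C(C)(C)C)C1 | starting material
19 | but-3-en-1-ylmagnesium bromide | C=CCC[Mg]Br | starting material
20 | trans-3-(but-3-en-1-yl)-4-(tert-butyldimethylsilyloxy)cyclopentan-1-one | O=C1C[C@H](CCC=C)[C@@H](O[Si](C)(C)C(C)(C)C)C1 | intermediate
21 | (S)-4-(but-3-en-1-yl)cyclopent-2-en-1-one | O=C1C=C[C@@H](CCC=C)C1 | intermediate
22 | trans-4-(but-3-en-1-yl)-5-methylcyclopent-2-en-1-one | O=C1C=C[C@@H](CCC=C)[C@@H]1C | intermediate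
23 | (R)-4-(but-3-en-1-yl)-5,5-dimethylcyclopent-2-en-1-one | O=C1C=C[C@@H](CCC=C)C1(C)C | intermediate
24 | (R)-5,5-dimethyl-4-(3-oxobutyl)cyclopent-2-en-1-one | O=C1C=C[C@@H](CCC(C)=O)C1(C)C | intermediate
25 | (3aR,4R,6aR)-4-hydroxy-1,1,4-trimethylhexahydropentalen-2(1H)-one (cis-fused; OH cis to both ring-fusion H) | O=C1C[C@@H]2[C@@H](CC[C@@]2(C)O)C1(C)C | intermediate
26 | 1,1,4-trimethyl-2,4-bis(trimethylsilyloxy)-1,3a,4,5,6,6a-hexahydropentalene | C[Si](C)(C)OC1=C[C@@H]2[C@@H](CC[C@@]2(C)O[Si](C)(C)C)C1(C)C | intermediate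
27 | dichloroketene [2+2] adduct of 26 (2,2-dichlorocyclobutanone; CCl2 on the silyloxy carbon) | ClC1(Cl)C(=O)[C@@H]2[C@@H]3[C@@H](CC[C@@]3(C)O[Si](C)(C)C)C(C)(C)[C@]12O[Si](C)(C)C | intermediate
28 | dechlorinated cyclobutanone from 27 | C1C(=O)[C@@H]2[C@@H]3[C@@H](CC[C@@]3(C)O[Si](C)(C)C)C(C)(C)[C@]12O[Si](C)(C)C | intermediate
29 | (1R,3aR,8aR)-1-hydroxy-1,4,4-trimethyloctahydroazulene-5,7-dione | O=C1CC(=O)C[C@@H]2[C@@H](CC[C@@]2(C)O)C1(C)C | intermediate
30 | (1R,3aR,8aR)-1-hydroxy-1,4,4,6-tetramethyloctahydroazulene-5,7-dione | O=C1C(C)C(=O)C[C@@H]2[C@@H](CC[C@@]2(C)O)C1(C)C | intermediate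
31 | (1R,3aR,8aR)-1,4,4,6-tetramethyl-1,7-bis(triethylsilyloxy)-2,3,3a,4,8,8a-hexahydroazulen-5(1H)-one | O=C1C(C)=C(O[Si](CC)(CC)CC)C[C@@H]2[C@@H](CC[C@@]2(C)O[Si](CC)(CC)CC)C1(C)C | intermediate
32 | 1,4,4,6-tetramethyl-1,7-bis(triethylsilyloxy)-1,2,3,3a,4,8a-hexahydroazulen-5-yl trifluoromethanesulfonate | O=S(=O)(OC1=C(C)C(O[Si](CC)(CC)CC)=C[C@@H]2[C@@H](CC[C@@]2(C)O[Si](CC)(CC)CC)C1(C)C)C(F)(F)F | intermediate
33 | B-alkyl-9-BBN from 17 (6-[2-(9-borabicyclo[3.3.1]nonan-9-yl)ethyl]) | CC(=O)O[C@@H]1CC[C@]2(C)[C@@H](CCB3C4CCCC3CCC4)[C@@](C)(O[Si](CC)(CC)CC)CC[C@H]2OC1(C)C | intermediate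
34 | Suzuki product as 7′-O-triethylsilyl dienol ether | CC(=O)O[C@@H]1CC[C@]2(C)[C@@H](CCC3=C(C)C(O[Si](CC)(CC)CC)=C[C@@H]4[C@@H](CC[C@@]4(C)O[Si](CC)(CC)CC)C3(C)C)[C@@](C)(O[Si](CC)(CC)CC)CC[C@H]2OC1(C)C | intermediate
35 | coupled 7′-enone, bis(triethylsilyl) ether | CC(=O)O[C@@H]1CC[C@]2(C)[C@@H](CCC3=C(C)C(=O)C[C@@H]4[C@@H](CC[C@@]4(C)O[Si](CC)(CC)CC)C3(C)C)[C@@](C)(O[Si](CC)(CC)CC)CC[C@H]2OC1(C)C | intermediate
36 | (7′R)-allylic alcohol, bis(triethylsilyl) ether | CC(=O)O[C@@H]1CC[C@]2(C)[C@@H](CCC3=C(C)[C@H](O)C[C@@H]4[C@@H](CC[C@@]4(C)O[Si](CC)(CC)CC)C3(C)C)[C@@](C)(O[Si](CC)(CC)CC)CC[C@H]2OC1(C)C | intermediate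
37 | CNP0157376.1 | CC(=O)O[C@@H]1CC[C@]2(C)[C@@H](CCC3=C(C)[C@H](O)C[C@@H]4[C@@H](CC[C@@]4(C)O)C3(C)C)[C@@](C)(O)CC[C@H]2OC1(C)C | target

**Count and risks**

Total steps: 26. Longest linear sequence: 16 steps (steps 1–13, then 24–26); the hydroazulene branch (steps 14–23) has 10 steps before the union.

Step 17. Simple reduction of the enone may outrun ketyl addition, or the ketyl may add with the opposite sense at the carbinol carbon. The fallback sets out from 24 and returns at 25. Kinetic deprotonation of the methyl ketone (LiN(i-Pr)2, PhNTf2, −78 °C) should give the terminal vinyl triflate F1. Intramolecular reductive Heck cyclisation (Pd(OAc)2, PPh3, HCO2Na, DMF) onto the enone β-carbon should give the cis-fused methylidene diquinanone F2. Mukaiyama hydration (Co(acac)2, PhSiH3, O2) should then deliver the hydroxyl to the tertiary radical from the convex face, giving 25.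

Step 23. The amide base may attack silicon instead of removing the γ-proton, or the hindered oxygen may be sulfonylated too slowly. The fallback sets out from 30 and returns at 37.
- Tf2O/Et3N at −78 °C should give the regioisomeric vinylogous triflate F3, sulfonylated at the oxygen remote from the gem-dimethyl group.
- Palladium-catalysed formate reduction (Pd(OAc)2, PPh3, HCO2H, Et3N) should give the α-methyl enone F4.
- Copper-catalysed conjugate borylation (CuCl, NaOt-Bu, a Josiphos-type bisphosphine, B2pin2, MeOH) should give the boronate F5 under ligand control, and NaBO3 oxidation the β-hydroxy ketone F6.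
- Et3SiOTf should give the bis-silyl ether F7, and KN(SiMe3)2/PhNTf2 the enol triflate F8 of the ketone, which is enolisable on one side only.
- Suzuki coupling of F8 with 33 under the conditions of step 24 (without the acid treatment) should give the tris-silyl ether F9, and HF·pyridine should give 37.

Step 24. Slow oxidative addition at the tetrasubstituted, electron-rich triflate may let protodeboronation and loss of the silyl dienol ether compete. The fallback sets out from 17 and returns at 34, which is hydrolysed to 35 as in step 24. Hydrozirconation of the vinyl group (Cp2Zr(H)Cl) and iodinolysis (I2) should give the primary iodide F10. Zinc insertion (Zn, LiCl, THF) should give the alkylzinc iodide F11, which tolerates the acetate. Negishi coupling with 32 (Pd2(dba)3, SPhos, THF–NMP) needs no aqueous base and has a faster transmetalation.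

**Further compounds**

F1 | step 17 | 4-[(1R)-5,5-dimethyl-4-oxocyclopent-2-en-1-yl]but-1-en-2-yl trifluoromethanesulfonate | O=C1C=C[C@@H](CCC(=C)OS(=O)(=O)C(F)(F)F)C1(C)C
F2 | step 17 | (3aR,6aR)-1,1-dimethyl-4-methylidenehexahydropentalen-2(1H)-one | O=C1C[C@@H]2[C@@H](CCC2=C)C1(C)C
F3 | step 23 | (1R,3aR,8aR)-1-hydroxy-1,4,4,6-tetramethyl-5-oxo-1,2,3,3a,4,5,8,8a-octahydroazulen-7-yl trifluoromethanesulfonate | O=C1C(C)=C(OS(=O)(=O)C(F)(F)F)C[C@@H]2[C@@H](CC[C@@]2(C)O)C1(C)C
F4 | step 23 | (1R,3aR,8aR)-1-hydroxy-1,4,4,6-tetramethyl-2,3,3a,4,8,8a-hexahydroazulen-5(1H)-one | O=C1C(C)=CC[C@@H]2[C@@H](CC[C@@]2(C)O)C1(C)C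
F5 | step 23 | 7-(pinacolboryl) ketone from F4 | O=C1C(C)[C@H](B2OC(C)(C)C(C)(C)O2)C[C@@H]3[C@@H](CC[C@@]3(C)O)C1(C)C
F6 | step 23 | (1R,3aR,7R,8aR)-1,7-dihydroxy-1,4,4,6-tetramethyloctahydroazulen-5(1H)-one | O=C1C(C)[C@H](O)C[C@@H]2[C@@H](CC[C@@]2(C)O)C1(C)C
F7 | step 23 | 1,7-bis(triethylsilyl) ether of F6 | O=C1C(C)[C@H](O[Si](CC)(CC)CC)C[C@@H]2[C@@H](CC[C@@]2(C)O[Si](CC)(CC)CC)C1(C)C
F8 | step 23 | (7R)-1,4,4,6-tetramethyl-1,7-bis(triethylsilyloxy)-1,2,3,3a,4,7,8,8a-octahydroazulen-5-yl trifluoromethanesulfonate | O=S(=O)(OC1=C(C)[C@H](O[Si](CC)(CC)CC)C[C@@H]2[C@@H](CC[C@@]2(C)O[Si](CC)(CC)CC)C1(C)C)C(F)(F)F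
F9 | step 23 | 7′-O-triethylsilyl ether of 36 | CC(=O)O[C@@H]1CC[C@]2(C)[C@@H](CCC3=C(C)[C@H](O[Si](CC)(CC)CC)C[C@@H]4[C@@H](CC[C@@]4(C)O[Si](CC)(CC)CC)C3(C)C)[C@@](C)(O[Si](CC)(CC)CC)CC[C@H]2OC1(C)C
F10 | step 24 | 6-(2-iodoethyl) analogue of 17 | CC(=O)O[C@@H]1CC[C@]2(C)[C@@H](CCI)[C@@](C)(O[Si](CC)(CC)CC)CC[C@H]2OC1(C)C
F11 | step 24 | alkylzinc iodide from F10 | CC(=O)O[C@@H]1CC[C@]2(C)[C@@H](CC[Zn]I)[C@@](C)(O[Si](CC)(CC)CC)CC[C@H]2OC1(C)C
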